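## Retrosynthetic overview

1. The C3'=C4' (E) alkene is made last. An ene–diene cross-metathesis joins a vinyl-bearing tetronic acid (west fragment) to a terminal (E)-1,3-diene (east fragment).
2. Key disconnection, west fragment: both ring C–O bonds (C5–O1 and O1–C2) are cut. A new titanium-enolate oxygenation places the ring oxygen on C5 of an acyclic 2-methyl-3-oxoacyl oxazolidinone, and the resulting alkoxide lactonises with loss of the auxiliary.
3. The keto imide comes from (R)-4-methylhex-5-enoic acid and (R)-4-benzyl-3-propanoyloxazolidin-2-one. The acid is made by oxidative cleavage of (R)-β-citronellene, which supplies C2'. The oxazolidinone sets a relay stereocentre that is erased later.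
4. East fragment: methylalumination/vinylation of a terminal alkyne gives the C6' methyl and the C4'–C5' bond. Reductive coupling of an aldehyde tosylhydrazone with furan-3-boronic acid gives the C13'–furan bond. Propargylation of (S)-citronellyl bromide, which supplies C10', gives the C7'–C8' bond.
5. Ring order: the furan is bought intact. The butenolide (tetronic acid) ring is the only ring formed, in step 7, before the fragments are joined.

Assumption: operations run in one flask or on unpurified crude material count as one step, and the two purchased terpenes are taken as enantiopure.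

Locants: ring atoms are O1 and C2–C5 of the furan-2(5H)-one; side-chain atoms C1'–C13' are counted outward from C5.

## Route

Step 1
Reactants: 1 (S)-citronellyl bromide; 2 1-(trimethylsilyl)propyne
Product: 4 [(6R)-6,10-dimethylundec-9-en-1-yn-1-yl]trimethylsilane, via lithiated silylpropyne 3 (not isolated)
Conditions: 2 (1.3 equiv), n-BuLi (1.25 equiv), THF, −78 → −20 °C; then 1, DMPU, −78 → 23 °C
Reagents that add atoms: none
Why: SN2 propargylation, in which the carbanion of 2 is alkylated at its CH2 terminus by the primary bromide (the silyl cap blocks the acetylide position and disfavours the allenyl mode), and the methyl-bearing centre of 1 is untouched, its descriptor changing from S to R only through CIP ranking.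

Step 2
Reactants: 4 [(6R)-6,10-dimethylundec-9-en-1-yn-1-yl]trimethylsilane
Product: 6 (4R)-4-methyl-9-(trimethylsilyl)non-8-ynal, via ozonide 5 (not isolated)
Conditions: O3, CH2Cl2, −78 °C; then Me2S, −78 → 23 °C
Reagents that add atoms: ozone, [O-][O+]=O
Why: Ozonolysis with reductive work-up, in which ozone takes the electron-rich trisubstituted alkene far faster than the silyl-capped alkyne, Me2S reduces ozonide 5 to the aldehyde, and no stereocentre is involved.

Step 3
Reactants: 6 (4R)-4-methyl-9-(trimethylsilyl)non-8-ynal; 7 furan-3-boronic acid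
Product: 12 3-[(4R)-4-methylnon-8-yn-1-yl]furan, via tosylhydrazone 8 (not isolated), via diazoalkane 9 (not isolated), via furylalkylboronic acid 10 (not isolated), via silyl alkyne 11 (not isolated)
Conditions: TsNHNH2 (1.05 equiv), 1,4-dioxane, 80 °C, 2 h; then 7 (1.5 equiv), K2CO3 (3 equiv), 110 °C, 4 h; cool, MeOH, 23 °C, 3 h
Reagents that add atoms: none
Why: Metal-free reductive coupling of a tosylhydrazone with a boronic acid (Barluenga type), in which base turns 8 into diazoalkane 9, the boron of 7 captures its carbon, furyl migrates from B to C with loss of N2 and the furylic boronic acid 10 protodeboronates, so CHO becomes CH2–furyl in one flask before K2CO3/MeOH strips the silyl cap, all without touching the remote stereocentre.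

Step 4
Reactants: 12 3-[(4R)-4-methylnon-8-yn-1-yl]furan; 13 vinyl bromide
Product: 15 3-[(4R,8E)-4,8-dimethylundeca-8,10-dien-1-yl]furan, via alkenylalane 14 (not isolated)
Conditions: Me3Al (2.5 equiv), Cp2ZrCl2 (0.25 equiv), CH2Cl2, 0 → 23 °C, 12 h; strip volatiles; THF, 13 (3 equiv, 1 M in THF), ZnCl2 (0.3 equiv), Pd(PPh3)4 (5 mol %), 23 °C
Reagents that add atoms: trimethylaluminium, C[Al](C)C
Why: Negishi zirconium-catalysed methylalumination adds Me and Al syn with Al at the terminus, which fixes the E trisubstituted C5'=C6' alkene, and the palladium/zinc co-catalysed Negishi alkenyl–alkenyl coupling with 13 proceeds with retention.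

Step 5
Reactants: 16 (R)-β-citronellene
Product: 19 (4R)-4-methylhex-5-enoic acid, via ozonide 17 (not isolated), via aldehyde 18 (not isolated)
Conditions: O3 (1.0 equiv, Sudan red 7B end point), CH2Cl2, −78 °C; Me2S; crude 18, NaClO2, NaH2PO4, 2-methylbut-2-ene, t-BuOH/H2O, 0 → 23 °C
Reagents that add atoms: ozone, [O-][O+]=O; sodium chlorite, [Na+].[O-]Cl=O
Why: Chemoselective ozonolysis (the trisubstituted alkene reacts well ahead of the vinyl group when ozone is stopped at the dye end point) followed by Pinnick oxidation of the crude volatile aldehyde, neither of which touches the allylic stereocentre that becomes C2'.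

Step 6
Reactants: 19 (4R)-4-methylhex-5-enoic acid; 20 (4R)-4-benzyl-3-propanoyl-1,3-oxazolidin-2-one
Product: 23 (4R)-4-benzyl-3-[(2S,6R)-2,6-dimethyl-3-oxooct-7-enoyl]-1,3-oxazolidin-2-one, via acid chloride 21 (not isolated), via lithium enolate 22 (not isolated)
Conditions: 19, (COCl)2 (1.2 equiv), DMF (cat.), CH2Cl2, 0 → 23 °C, concentrate; 20, LiN(iPr)2 (1.05 equiv), THF, −78 °C, 30 min; add 21 in THF, −78 °C, 20 min; aq. NH4Cl
Reagents that add atoms: none
Why: Evans asymmetric acylation, in which the chelated Z lithium enolate 22 is C-acylated by 21 on the face opposite the benzyl group, setting the (2S) relay centre in the same sense as imide alkylation, while allylic strain keeps the new C2–H from being removed so the keto imide does not epimerise.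

Step 7
Reactants: 23 (4R)-4-benzyl-3-[(2S,6R)-2,6-dimethyl-3-oxooct-7-enoyl]-1,3-oxazolidin-2-one
Product: 26 (5R)-4-hydroxy-3-methyl-5-[(2R)-2-methylbut-3-en-1-yl]furan-2(5H)-one, via titanium enolate 24 (not isolated), via titanium alkoxide 25 (not isolated)
Conditions: TiCl4 (1.1 equiv), iPr2NEt (1.15 equiv), CH2Cl2, −10 °C, 1 h; 2-(benzenesulfonyl)-3-phenyloxaziridine (1.05 equiv), −78 → −20 °C, 2 h; then 23 °C, 2 h; aq. citric acid; extract into aq. NaHCO3, re-acidify
Reagents that add atoms: 2-(benzenesulfonyl)-3-phenyloxaziridine, O=S(=O)(N1OC1c1ccccc1)c1ccccc1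
Why: Proposed new method: soft enolisation of 2-methyl-3-oxoacyl oxazolidinones with TiCl4/iPr2NEt is established in the titanium aldol of beta-keto imides, where it removes a C4 proton and leaves C2–H alone (allylic strain holds C2–H out of alignment with the carbonyl pi systems) to give the chelated Z enolate 24 whose C2 methyl covers one face; what has not been shown is oxygen transfer to this enolate, and here the N-sulfonyloxaziridine (Davis-type enolate hydroxylation, enolate carbon attacking the oxaziridine oxygen, possibly templated by titanium) should deliver O to C4 anti to that methyl, the same face aldehydes take in the 2,4-syn titanium aldol, which for (2S) gives the (4R) C–O bond; alkoxide 25 then attacks the titanium-activated exocyclic imide carbonyl (5-exo-trig lactonisation, the second C–O bond), the auxiliary is expelled and the ring enolises, so the relay centre is erased and only (5R) remains.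

Step 8
Reactants: 26 (5R)-4-hydroxy-3-methyl-5-[(2R)-2-methylbut-3-en-1-yl]furan-2(5H)-one; 15 3-[(4R,8E)-4,8-dimethylundeca-8,10-dien-1-yl]furan
Product: 27 (5R)-5-[(2R,3E,5E,10R)-13-(furan-3-yl)-2,6,10-trimethyltrideca-3,5-dien-1-yl]-4-hydroxy-3-methylfuran-2(5H)-one
Conditions: second-generation Hoveyda–Grubbs catalyst RuCl2(H2IMes)(=CH-C6H4-2-OiPr) (2 × 5 mol %), 1,4-benzoquinone (10 mol %), 15 (1.5 equiv), CH2Cl2 (0.1 M), 40 °C, argon sparge
Reagents that add atoms: none
Why: Ene–diene cross-metathesis, in which only the two monosubstituted alkenes are accessible to ruthenium (the trisubstituted C5'=C6' alkene and the ring C=C are too hindered), ethene loss drives the reaction, the E geometry of C3'=C4' follows from the thermodynamic preference of a conjugated alkene next to the branched C2', and benzoquinone quenches ruthenium hydrides that could migrate the alkene and erode C2'.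

## Compound list

1 | (S)-citronellyl bromide, (6S)-8-bromo-2,6-dimethyloct-2-ene | BrCC[C@@H](C)CCC=C(C)C | starting material
2 | 1-(trimethylsilyl)propyne | CC#C[Si](C)(C)C | starting material
3 | 3-lithio-1-(trimethylsilyl)propyne | [Li]CC#C[Si](C)(C)C | intermediate
4 | [(6R)-6,10-dimethylundec-9-en-1-yn-1-yl]trimethylsilane | C[Si](C)(C)C#CCCC[C@@H](C)CCC=C(C)C | intermediate
5 | 3,3-dimethyl-5-[(3R)-3-methyl-8-(trimethylsilyl)oct-7-yn-1-yl]-1,2,4-trioxolane (ring CH epimers) | C[Si](C)(C)C#CCCC[C@@H](C)CCC1OOC(C)(C)O1 | intermediate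
6 | (4R)-4-methyl-9-(trimethylsilyl)non-8-ynal | C[Si](C)(C)C#CCCC[C@@H](C)CCC=O | intermediate
7 | furan-3-boronic acid | OB(O)c1ccoc1 | starting material
8 | N'-[(4R)-4-methyl-9-(trimethylsilyl)non-8-yn-1-ylidene]-4-methylbenzenesulfonohydrazide | C[Si](C)(C)C#CCCC[C@@H](C)CCC=NNS(=O)(=O)c1ccc(C)cc1 | intermediate
9 | [(6R)-9-diazo-6-methylnon-1-yn-1-yl]trimethylsilane | C[Si](C)(C)C#CCCC[C@@H](C)CCC=[N+]=[N-] | intermediate
10 | [(4R)-1-(furan-3-yl)-4-methyl-9-(trimethylsilyl)non-8-yn-1-yl]boronic acid (C1 epimers) | C[Si](C)(C)C#CCCC[C@@H](C)CCC(B(O)O)c1ccoc1 | intermediate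
11 | 3-[(4S)-4-methyl-9-(trimethylsilyl)non-8-yn-1-yl]furan (same spatial arrangement; S only because silicon raises the alkyne arm in CIP ranking) | C[Si](C)(C)C#CCCC[C@@H](C)CCCc1ccoc1 | intermediate
12 | 3-[(4R)-4-methylnon-8-yn-1-yl]furan | C#CCCC[C@@H](C)CCCc1ccoc1 | intermediate
13 | vinyl bromide (bromoethene) | C=CBr | starting material
14 | [(1E,6S)-9-(furan-3-yl)-2,6-dimethylnon-1-en-1-yl]dimethylalane (same spatial arrangement; S through CIP ranking of Al) | C[Al](C)/C=C(\C)CCC[C@@H](C)CCCc1ccoc1 | intermediate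
15 | 3-[(4R,8E)-4,8-dimethylundeca-8,10-dien-1-yl]furan | C=C/C=C(\C)CCC[C@@H](C)CCCc1ccoc1 | intermediate
16 | (R)-β-citronellene, (3R)-3,7-dimethylocta-1,6-diene | CC(C)=CCC[C@@H](C)C=C | starting material
17 | 3,3-dimethyl-5-[(3R)-3-methylpent-4-en-1-yl]-1,2,4-trioxolane (ring CH epimers) | C=C[C@H](C)CCC1OOC(C)(C)O1 | intermediate
18 | (4R)-4-methylhex-5-enal | C=C[C@H](C)CCC=O | intermediate
19 | (4R)-4-methylhex-5-enoic acid | C=C[C@H](C)CCC(=O)O | intermediate
20 | (4R)-4-benzyl-3-propanoyl-1,3-oxazolidin-2-one | CCC(=O)N1C(=O)OC[C@H]1Cc1ccccc1 | starting material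
21 | (4R)-4-methylhex-5-enoyl chloride | C=C[C@H](C)CCC(=O)Cl | intermediate
22 | lithium (Z)-enolate of 20 | C/C=C(\O[Li])N1C(=O)OC[C@H]1Cc1ccccc1 | intermediate
23 | (4R)-4-benzyl-3-[(2S,6R)-2,6-dimethyl-3-oxooct-7-enoyl]-1,3-oxazolidin-2-one | C=C[C@H](C)CCC(=O)[C@H](C)C(=O)N1C(=O)OC[C@H]1Cc1ccccc1 | intermediate
24 | trichlorotitanium (3Z)-enolate of 23, (2S,6R) retained | C=C[C@H](C)C/C=C(\O[Ti](Cl)(Cl)Cl)[C@H](C)C(=O)N1C(=O)OC[C@H]1Cc1ccccc1 | intermediate
25 | trichlorotitanium alkoxide of (4R)-4-benzyl-3-[(2S,4R,6R)-4-hydroxy-2,6-dimethyl-3-oxooct-7-enoyl]-1,3-oxazolidin-2-one | C=C[C@H](C)C[C@@H](O[Ti](Cl)(Cl)Cl)C(=O)[C@H](C)C(=O)N1C(=O)OC[C@H]1Cc1ccccc1 | intermediate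
26 | (5R)-4-hydroxy-3-methyl-5-[(2R)-2-methylbut-3-en-1-yl]furan-2(5H)-one | CC1=C(O)[C@@H](C[C@@H](C)C=C)OC1=O | intermediate
27 | (5R)-5-[(2R,3E,5E,10R)-13-(furan-3-yl)-2,6,10-trimethyltrideca-3,5-dien-1-yl]-4-hydroxy-3-methylfuran-2(5H)-one | CC1=C(O)[C@@H](C[C@@H](C)/C=C/C=C(\C)CCC[C@@H](C)CCCc2ccoc2)OC1=O | target

## Step count and risks

Total step count: 8. Longest linear sequence: 5 (steps 1, 2, 3, 4, 8). The west branch is 4 steps (5, 6, 7, 8).

**Step 7 (the new oxygenation–lactonisation).**
- Oxygen transfer from an N-sulfonyloxaziridine to a trichlorotitanium enolate is unproven and may be slow.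
- The facial bias may be weaker than in the closed aldol transition state.
- Surplus oxidant could hydroxylate C3 of the tetronate.
- The fallback uses known chemistry only. It sets out from 19 (by way of acid chloride 21, made as in step 6) and comes back at 26.
- Acid chloride 21 N-acylates (R)-4-benzyloxazolidin-2-one (Et3N, DMAP cat., CH2Cl2) to give (4R)-4-benzyl-3-[(4R)-4-methylhex-5-enoyl]-1,3-oxazolidin-2-one F1.
- NaN(SiMe3)2 in THF at −78 °C forms the chelated sodium (Z)-enolate of this imide F2. The same oxaziridine hydroxylates it opposite the benzyl group (auxiliary-controlled enolate hydroxylation) to (4R)-4-benzyl-3-[(2R,4R)-2-hydroxy-4-methylhex-5-enoyl]-1,3-oxazolidin-2-one F3.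
- MeOMgBr in MeOH at 0 °C releases methyl (2R,4R)-2-hydroxy-4-methylhex-5-enoate F4.
- Propanoyl chloride and pyridine give methyl (2R,4R)-4-methyl-2-(propanoyloxy)hex-5-enoate F5.
- LiN(SiMe3)2 (2.2 equiv, THF, −78 → 0 °C) closes the ring by Dieckmann condensation to 26.
- This replaces steps 6 and 7 by five operations.

**Step 8 (ene–diene cross-metathesis).**
- The vinyl-substituted ruthenium alkylidene derived from 15 is sluggish.
- Homodimers of both partners compete.
- The E/Z ratio may fall short.
- The acidic tetronic acid may slow the catalyst.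
- The fallback moves the union to the C4'–C5' bond, with both alkene geometries preset. It sets out from 26 and from 12, and comes back at 27.
- Cross-metathesis of 26 with vinylboronic acid pinacol ester (same ruthenium catalyst, CH2Cl2, 40 °C) gives (5R)-4-hydroxy-3-methyl-5-[(2R,3E)-2-methyl-4-(4,4,5,5-tetramethyl-1,3,2-dioxaborolan-2-yl)but-3-en-1-yl]furan-2(5H)-one F6.
- Alkyne 12 is carboaluminated to 14 as in step 4 and quenched with I2 (THF, −30 °C) to give 3-[(4S,8E)-9-iodo-4,8-dimethylnon-8-en-1-yl]furan F7. The spatial arrangement is unchanged; the S descriptor arises only from the CIP ranking of iodine.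
- Suzuki–Miyaura coupling (Pd(dppf)Cl2, Cs2CO3 3.5 equiv, THF/H2O, 23 °C) joins the two to 27.

**Step 3 (reductive coupling).**
- The aliphatic diazoalkane 9 can collapse to the terminal alkene or to an azine.
- Boronic acid 7 can protodeboronate at 110 °C.
- Premature loss of the silyl cap would expose the alkyne to pyrazole formation.
- The fallback replaces the coupling by polar addition and radical deoxygenation. It sets out from 6 and comes back at 11, which K2CO3/MeOH converts to 12 as in step 3.
- 3-Bromofuran and n-BuLi (THF, −78 °C) give 3-furyllithium F8. This adds to 6 to give (4R)-1-(furan-3-yl)-4-methyl-9-(trimethylsilyl)non-8-yn-1-ol F9, whose C1 epimers are of no consequence.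
- 1,1'-Thiocarbonyldiimidazole (DMAP, CH2Cl2) gives O-[(4R)-1-(furan-3-yl)-4-methyl-9-(trimethylsilyl)non-8-yn-1-yl] 1H-imidazole-1-carbothioate F10.
- Bu3SnH/AIBN in toluene at 80 °C (Barton–McCombie deoxygenation) delivers 11.

Further compounds
F1 | step 7 | (4R)-4-benzyl-3-[(4R)-4-methylhex-5-enoyl]-1,3-oxazolidin-2-one | C=C[C@H](C)CCC(=O)N1C(=O)OC[C@H]1Cc1ccccc1
F2 | step 7 | sodium (Z)-enolate of F1 | C=C[C@H](C)C/C=C(\O[Na])N1C(=O)OC[C@H]1Cc1ccccc1
F3 | step 7 | (4R)-4-benzyl-3-[(2R,4R)-2-hydroxy-4-methylhex-5-enoyl]-1,3-oxazolidin-2-one | C=C[C@H](C)C[C@@H](O)C(=O)N1C(=O)OC[C@H]1Cc1ccccc1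
F4 | step 7 | methyl (2R,4R)-2-hydroxy-4-methylhex-5-enoate | C=C[C@H](C)C[C@@H](O)C(=O)OC
F5 | step 7 | methyl (2R,4R)-4-methyl-2-(propanoyloxy)hex-5-enoate | C=C[C@H](C)C[C@@H](OC(=O)CC)C(=O)OC
F6 | step 8 | (5R)-4-hydroxy-3-methyl-5-[(2R,3E)-2-methyl-4-(4,4,5,5-tetramethyl-1,3,2-dioxaborolan-2-yl)but-3-en-1-yl]furan-2(5H)-one | CC1=C(O)[C@@H](C[C@@H](C)/C=C/B2OC(C)(C)C(C)(C)O2)OC1=O
F7 | step 8 | 3-[(4S,8E)-9-iodo-4,8-dimethylnon-8-en-1-yl]furan | I/C=C(\C)CCC[C@@H](C)CCCc1ccoc1
F8 | step 3 | 3-furyllithium | [Li]c1ccoc1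
F9 | step 3 | (4R)-1-(furan-3-yl)-4-methyl-9-(trimethylsilyl)non-8-yn-1-ol (C1 epimers) | C[Si](C)(C)C#CCCC[C@@H](C)CCC(O)c1ccoc1
F10 | step 3 | O-[(4R)-1-(furan-3-yl)-4-methyl-9-(trimethylsilyl)non-8-yn-1-yl] 1H-imidazole-1-carbothioate (C1 epimers) | C[Si](C)(C)C#CCCC[C@@H](C)CCC(OC(=S)n1ccnc1)c1ccoc1
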